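**Strategy.** The synthesis rests on cutting the central benzene ring between C1, the hydroxyl-bearing carbon flanked by both arms, and C6, one arm-bearing carbon. The ring's alternation of oxygenated carbons (C1, C3, C5) with carbon-substituted ones (C2, C4, C6) is what a 3-silyloxy-4-(1-benzyloxyalkenyl)cyclobutenone delivers on heating: four-electron opening to a dienylketene and six-electron closure make the C1–C6 bond and the arene in one operation. The precursor is cyclobutenone 16, carrying both (R)-configured syncarpyl arms as benzyl enol ethers (chosen over methyl so that the final unmasking is a neutral hydrogenolysis), assembled from one enantioenriched alkyne by vinylketene–siloxyalkyne [2+2] cycloaddition.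

Key step: step 10

Remarks before the steps:
- Abbreviation: SynBn = 2-(benzyloxy)-3,3,5,5-tetramethyl-4,6-dioxocyclohex-1-en-1-yl (the syncarpyl ring as its benzyl enol ether).
- Arene numbering: C1 carries the hydroxyl between the arms, C2 and C6 the arms, C3 the silyloxy group, C4 hydrogen (later isobutyryl), C5 the benzyloxy group.
- The choice of pybox antipode in step 2 decides which face of the copper allenylidene is attacked, and so sets the methine of both arms; the route is written for the (R) series.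
- The arm methine keeps one spatial arrangement throughout; its descriptor reads (S) in 9 and 11–14 only because the neighbouring CH2 ranks below isopropyl.

Step 1
Reactants: 1 rac-4-methylpent-1-yn-3-ol
Product: 2 rac-4-methylpent-1-yn-3-yl pentafluorobenzoate
Conditions: C6F5COCl, Et3N, DMAP (cat.), CH2Cl2, 0 °C to rt
Reagents that add atoms: pentafluorobenzoyl chloride, O=C(Cl)c1c(F)c(F)c(F)c(F)c1F
Why: DMAP-catalysed acylation of the secondary alcohol gives an electron-poor ester that ionises readily from an aliphatic propargylic position; the stereocentre may stay racemic because step 2 erases it.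

Step 2
Reactants: 2 rac-4-methylpent-1-yn-3-yl pentafluorobenzoate; 3 syncarpic acid
Product: 4 (R)-5-hydroxy-2,2,6,6-tetramethyl-4-(4-methylpent-1-yn-3-yl)cyclohex-4-ene-1,3-dione
Conditions: Cu(MeCN)4BF4 (5 mol %), C2-symmetric 2,6-bis(4-phenyl-4,5-dihydro-1,3-oxazol-2-yl)pyridine (6 mol %, antipode that leads to (R)-4), iPr2NEt (1.2 equiv), MeOH, −20 °C; aq. NH4Cl/Na2EDTA quench
Reagents that add atoms: none
Why: Copper-catalysed asymmetric propargylic substitution, in which the monovalent copper acetylide loses pentafluorobenzoate to give a planar copper allenylidene that C2 of the syncarpate attacks at the γ-carbon on the face left open by the pybox ligand, so the racemic ester converges on the (R) methine.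

Step 3
Reactants: 4 (R)-5-hydroxy-2,2,6,6-tetramethyl-4-(4-methylpent-1-yn-3-yl)cyclohex-4-ene-1,3-dione
Product: 5 (3R)-3-(SynBn)-4-methylpent-1-yne
Conditions: BnBr, K2CO3, DMF, rt
Reagents that add atoms: benzyl bromide, BrCc1ccccc1
Why: Williamson-type O-alkylation of the vinylogous acid, directed to oxygen because C2 already carries a branched substituent between two carbonyls; both enol oxygens give the same compound and the methine is untouched.

Step 4
Reactants: 5 (3R)-3-(SynBn)-4-methylpent-1-yne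
Product: 7 (3R)-3-(SynBn)-4-methyl-1-[(triisopropylsilyl)oxy]pent-1-yne, via lithium ynolate 6 (not isolated)
Conditions: LiN(SiMe3)2 (2.2 equiv), t-BuOOH (1.1 equiv), THF, −78 to 0 °C; then iPr3SiOTf, −78 °C
Reagents that add atoms: tert-butyl hydroperoxide, CC(C)(C)OO; triisopropylsilyl trifluoromethanesulfonate, CC(C)[Si](OS(=O)(=O)C(F)(F)F)(C(C)C)C(C)C
Why: Oxygen transfer from lithium tert-butyl peroxide to the lithium acetylide gives the ynolate, which the bulky silyl triflate traps on oxygen; the non-nucleophilic amide base spares the hindered ketone and the vinylogous ester and does not deprotonate the methine.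

Step 5
Reactants: 5 (3R)-3-(SynBn)-4-methylpent-1-yne
Product: 9 (3S)-3-(SynBn)-4-methylpentanal, via alkenylborane 8 (not isolated)
Conditions: Cy2BH, THF, 0 °C to rt; then 30% H2O2, aq. NaHCO3, 0 °C
Reagents that add atoms: hydrogen peroxide, OO
Why: Anti-Markovnikov hydroboration of the terminal alkyne by a hindered dialkylborane (boron to the terminal carbon) and buffered oxidation of the alkenylborane give the aldehyde, while the flanked ketone and the vinylogous ester react far more slowly.

Step 6
Reactants: 9 (3S)-3-(SynBn)-4-methylpentanal; 10 ethyl diazoacetate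
Product: 11 ethyl (5S)-5-(SynBn)-6-methyl-3-oxoheptanoate
Conditions: SnCl2 (10 mol %), CH2Cl2, rt
Reagents that add atoms: none
Why: Roskamp reaction, in which the diazo carbon adds to the SnCl2-activated aldehyde and a 1,2-hydride shift with loss of dinitrogen gives the β-keto ester two carbons longer.

Step 7
Reactants: 11 ethyl (5S)-5-(SynBn)-6-methyl-3-oxoheptanoate
Product: 12 ethyl (2E,5S)-3-(benzyloxy)-5-(SynBn)-6-methylhept-2-enoate
Conditions: BnOH, PPh3, DIAD, toluene, 0 °C to rt
Reagents that add atoms: benzyl alcohol, OCc1ccccc1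
Why: Mitsunobu alkylation of the acidic β-keto ester, whose enolate attacks the benzyloxyphosphonium ion through oxygen to give the enol ether, expected mainly as the (E) isomer; the geometry is of no consequence for step 9.

Step 8
Reactants: 12 ethyl (2E,5S)-3-(benzyloxy)-5-(SynBn)-6-methylhept-2-enoate
Product: 13 (2E,5S)-3-(benzyloxy)-5-(SynBn)-6-methylhept-2-enoic acid
Conditions: LiOH·H2O, THF/MeOH/H2O, rt; then 1 M HCl to pH 4, 0 °C
Reagents that add atoms: lithium hydroxide, [Li+].[OH-]
Why: Saponification at the ester carbonyl; the syncarpyl enol ether is shielded at its β-carbon by the gem-dimethyl group and the C2 substituent, and the mild acidification avoids enol ether hydrolysis.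

Step 9
Reactants: 13 (2E,5S)-3-(benzyloxy)-5-(SynBn)-6-methylhept-2-enoic acid; 7 (3R)-3-(SynBn)-4-methyl-1-[(triisopropylsilyl)oxy]pent-1-yne
Product: 16 4-[(3R)-1-(benzyloxy)-3-(SynBn)-4-methylpent-1-en-1-yl]-2-[(1R)-1-(SynBn)-2-methylpropyl]-3-[(triisopropylsilyl)oxy]cyclobut-2-en-1-one, via acid chloride 14 (not isolated), via vinylketene 15 (not isolated)
Conditions: 13, Me2C=C(Cl)NMe2, CH2Cl2, 0 °C; solution added slowly to 7, Et3N, CH2Cl2, 0 °C to rt; salts filtered off cold, crude 16 used at once
Reagents that add atoms: none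
Why: Neutral chlorination, 1,4-dehydrochlorination at the γ-CH2 to the vinylketene and ketene–ynol ether [2+2] cycloaddition, in which the ketene carbonyl carbon bonds to the nucleophilic arm-bearing alkyne carbon and the ketene α-carbon to the silyloxy carbon; this fixes the regiochemistry, and C4 and the alkene geometry need no control.

Step 10
Reactants: 16 4-[(3R)-1-(benzyloxy)-3-(SynBn)-4-methylpent-1-en-1-yl]-2-[(1R)-1-(SynBn)-2-methylpropyl]-3-[(triisopropylsilyl)oxy]cyclobut-2-en-1-one
Product: 19 3-(benzyloxy)-2,6-bis[(1R)-1-(SynBn)-2-methylpropyl]-5-[(triisopropylsilyl)oxy]phenol, via dienylketene 17 (not isolated), via cyclohexadienone 18 (not isolated)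
Conditions: toluene (0.02 M), BHT (trace), 90 °C, argon
Reagents that add atoms: none
Why: Heating breaks the C1–C4 bond of the cyclobutenone in a conrotatory four-electron opening to dienylketene 17; because this opening is reversible, material that opens with the alkenyl group turned away recloses and is drained through the isomer in which ketene and alkenyl group are cis. That isomer undergoes a thermally allowed disrotatory six-electron electrocyclisation in which the ketene carbon bonds to the alkene terminus, closing the only new ring (the six-membered carbocycle), and cyclohexa-2,4-dienone 18 tautomerises irreversibly to phenol 19. The closest known reaction type is the closing stage of vinylketene-based benzannulations and the related rearrangement of 4-alkenylcyclobutenones to phenols. No stereocentre is created, since C4 of 16 and C6 of 18 become aromatic, and the two (R) methines stay intact because the benzylated enols cannot act as leaving groups or acidify them. The selectivity needed is regiochemical (hydroxyl between the arms, silyloxy and benzyloxy on the other oxygenated carbons) and is dictated by the connectivity of 16, while neutral base-free conditions keep the new hindered phenol from adding to the neighbouring enol ethers.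

Step 11
Reactants: 19 3-(benzyloxy)-2,6-bis[(1R)-1-(SynBn)-2-methylpropyl]-5-[(triisopropylsilyl)oxy]phenol
Product: 20 5-(benzyloxy)-2,4-bis[(1R)-1-(SynBn)-2-methylpropyl]benzene-1,3-diol
Conditions: Bu4NF, AcOH, THF, 0 °C
Reagents that add atoms: none
Why: Fluoride cleaves the aryl silyl ether, and the acetic acid buffer protonates the phenoxide at once so that it cannot add to the adjacent enol ether; benzyl ethers are inert.

Step 12
Reactants: 20 5-(benzyloxy)-2,4-bis[(1R)-1-(SynBn)-2-methylpropyl]benzene-1,3-diol; 21 isobutyryl chloride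
Product: 23 1-{2-(benzyloxy)-4,6-dihydroxy-3,5-bis[(1R)-1-(SynBn)-2-methylpropyl]phenyl}-2-methylpropan-1-one, via magnesium phenoxide 22 (not isolated)
Conditions: EtMgBr (2.0 equiv), Et2O/toluene, 0 °C; then 21 (1.1 equiv), toluene, 0 °C to rt; aq. NH4Cl
Reagents that add atoms: none
Why: Metal-templated Friedel–Crafts-type ortho-acylation of a bromomagnesium phenoxide, in which the acyl chloride coordinated to magnesium is delivered to the only unsubstituted ring carbon (ortho to O3, para to O1) without a strong Lewis acid that would strip the benzyl enol ethers; phenol deprotonation by the Grignard reagent is far faster than its addition to the hindered carbonyls.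

Step 13
Reactants: 23 1-{2-(benzyloxy)-4,6-dihydroxy-3,5-bis[(1R)-1-(SynBn)-2-methylpropyl]phenyl}-2-methylpropan-1-one
Product: 24 myrtucommulone A
Conditions: H2 (1 atm), 10% Pd/C, EtOAc, rt
Reagents that add atoms: none
Why: Hydrogenolysis of the aryl benzyl ether and both benzyl enol ethers frees the third phenol and the two syncarpyl enols under neutral room-temperature conditions, which spare the tetrasubstituted enol double bonds and the hydrogen-bonded aryl ketone and avoid acid-induced cyclodehydration or retro-Michael scrambling of the methines.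

**Compound list**

1 | rac-4-methylpent-1-yn-3-ol | CC(C)C(O)C#C | starting material
2 | rac-4-methylpent-1-yn-3-yl pentafluorobenzoate | CC(C)C(OC(=O)c1c(F)c(F)c(F)c(F)c1F)C#C | intermediate
3 | syncarpic acid (2,2,4,4-tetramethylcyclohexane-1,3,5-trione) | CC1(C)C(=O)CC(=O)C(C)(C)C1=O | starting material
4 | (R)-5-hydroxy-2,2,6,6-tetramethyl-4-(4-methylpent-1-yn-3-yl)cyclohex-4-ene-1,3-dione | C#C[C@H](C1=C(O)C(C)(C)C(=O)C(C)(C)C1=O)C(C)C | intermediate
5 | 5-(benzyloxy)-2,2,6,6-tetramethyl-4-[(3R)-4-methylpent-1-yn-3-yl]cyclohex-4-ene-1,3-dione, i.e. (3R)-3-(SynBn)-4-methylpent-1-yne | C#C[C@H](C1=C(OCc2ccccc2)C(C)(C)C(=O)C(C)(C)C1=O)C(C)C | intermediate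
6 | lithium (3R)-3-(SynBn)-4-methylpent-1-yn-1-olate | [Li+].[O-]C#C[C@H](C1=C(OCc2ccccc2)C(C)(C)C(=O)C(C)(C)C1=O)C(C)C | intermediate (not isolated)
7 | (3R)-3-(SynBn)-4-methyl-1-[(triisopropylsilyl)oxy]pent-1-yne | CC(C)[Si](C(C)C)(C(C)C)OC#C[C@H](C1=C(OCc2ccccc2)C(C)(C)C(=O)C(C)(C)C1=O)C(C)C | intermediate
8 | dicyclohexyl[(1E,3R)-3-(SynBn)-4-methylpent-1-en-1-yl]borane | C1CCCCC1B(C1CCCCC1)/C=C/[C@H](C1=C(OCc2ccccc2)C(C)(C)C(=O)C(C)(C)C1=O)C(C)C | intermediate (not isolated)
9 | (3S)-3-(SynBn)-4-methylpentanal | O=CC[C@H](C1=C(OCc2ccccc2)C(C)(C)C(=O)C(C)(C)C1=O)C(C)C | intermediate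
10 | ethyl diazoacetate | CCOC(=O)C=[N+]=[N-] | starting material
11 | ethyl (5S)-5-(SynBn)-6-methyl-3-oxoheptanoate | CCOC(=O)CC(=O)C[C@H](C1=C(OCc2ccccc2)C(C)(C)C(=O)C(C)(C)C1=O)C(C)C | intermediate
12 | ethyl (2E,5S)-3-(benzyloxy)-5-(SynBn)-6-methylhept-2-enoate | CCOC(=O)/C=C(/OCc1ccccc1)C[C@H](C1=C(OCc2ccccc2)C(C)(C)C(=O)C(C)(C)C1=O)C(C)C | intermediate
13 | (2E,5S)-3-(benzyloxy)-5-(SynBn)-6-methylhept-2-enoic acid | OC(=O)/C=C(/OCc1ccccc1)C[C@H](C1=C(OCc2ccccc2)C(C)(C)C(=O)C(C)(C)C1=O)C(C)C | intermediate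
14 | (2E,5S)-3-(benzyloxy)-5-(SynBn)-6-methylhept-2-enoyl chloride | ClC(=O)/C=C(/OCc1ccccc1)C[C@H](C1=C(OCc2ccccc2)C(C)(C)C(=O)C(C)(C)C1=O)C(C)C | intermediate (not isolated)
15 | (5R)-3-(benzyloxy)-5-(SynBn)-6-methylhepta-1,3-dien-1-one (vinylketene, C3=C4 geometry unassigned) | O=C=CC(OCc1ccccc1)=C[C@H](C1=C(OCc2ccccc2)C(C)(C)C(=O)C(C)(C)C1=O)C(C)C | intermediate (not isolated)
16 | 4-[(3R)-1-(benzyloxy)-3-(SynBn)-4-methylpent-1-en-1-yl]-2-[(1R)-1-(SynBn)-2-methylpropyl]-3-[(triisopropylsilyl)oxy]cyclobut-2-en-1-one (C4 and alkene geometry unassigned) | O=C1C([C@H](C2=C(OCc3ccccc3)C(C)(C)C(=O)C(C)(C)C2=O)C(C)C)=C(O[Si](C(C)C)(C(C)C)C(C)C)C1C(OCc1ccccc1)=C[C@H](C1=C(OCc2ccccc2)C(C)(C)C(=O)C(C)(C)C1=O)C(C)C | intermediate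
17 | (7R)-5-(benzyloxy)-7-(SynBn)-8-methyl-2-[(1R)-1-(SynBn)-2-methylpropyl]-3-[(triisopropylsilyl)oxy]nona-1,3,5-trien-1-one (dienylketene) | O=C=C([C@H](C2=C(OCc3ccccc3)C(C)(C)C(=O)C(C)(C)C2=O)C(C)C)C(O[Si](C(C)C)(C(C)C)C(C)C)=CC(OCc1ccccc1)=C[C@H](C1=C(OCc2ccccc2)C(C)(C)C(=O)C(C)(C)C1=O)C(C)C | intermediate (not isolated)
18 | 5-(benzyloxy)-2,6-bis[(1R)-1-(SynBn)-2-methylpropyl]-3-[(triisopropylsilyl)oxy]cyclohexa-2,4-dien-1-one (C6 unassigned) | O=C1C([C@H](C2=C(OCc3ccccc3)C(C)(C)C(=O)C(C)(C)C2=O)C(C)C)=C(O[Si](C(C)C)(C(C)C)C(C)C)C=C(OCc2ccccc2)C1[C@H](C2=C(OCc3ccccc3)C(C)(C)C(=O)C(C)(C)C2=O)C(C)C | intermediate (not isolated)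
19 | 3-(benzyloxy)-2,6-bis[(1R)-1-(SynBn)-2-methylpropyl]-5-[(triisopropylsilyl)oxy]phenol | Oc1c([C@H](C2=C(OCc3ccccc3)C(C)(C)C(=O)C(C)(C)C2=O)C(C)C)c(O[Si](C(C)C)(C(C)C)C(C)C)cc(OCc2ccccc2)c1[C@H](C2=C(OCc3ccccc3)C(C)(C)C(=O)C(C)(C)C2=O)C(C)C | intermediate
20 | 5-(benzyloxy)-2,4-bis[(1R)-1-(SynBn)-2-methylpropyl]benzene-1,3-diol | Oc1c([C@H](C2=C(OCc3ccccc3)C(C)(C)C(=O)C(C)(C)C2=O)C(C)C)c(O)cc(OCc2ccccc2)c1[C@H](C2=C(OCc3ccccc3)C(C)(C)C(=O)C(C)(C)C2=O)C(C)C | intermediate
21 | isobutyryl chloride | CC(C)C(=O)Cl | starting material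
22 | bis(bromomagnesium) salt of diol 20 | Br[Mg]Oc1c([C@H](C2=C(OCc3ccccc3)C(C)(C)C(=O)C(C)(C)C2=O)C(C)C)c(O[Mg]Br)cc(OCc2ccccc2)c1[C@H](C2=C(OCc3ccccc3)C(C)(C)C(=O)C(C)(C)C2=O)C(C)C | intermediate (not isolated)
23 | 1-{2-(benzyloxy)-4,6-dihydroxy-3,5-bis[(1R)-1-(SynBn)-2-methylpropyl]phenyl}-2-methylpropan-1-one | CC(C)C(=O)c1c(O)c([C@H](C2=C(OCc3ccccc3)C(C)(C)C(=O)C(C)(C)C2=O)C(C)C)c(O)c([C@H](C2=C(OCc3ccccc3)C(C)(C)C(=O)C(C)(C)C2=O)C(C)C)c1OCc1ccccc1 | intermediate
24 | myrtucommulone A, (R,R) isomer | CC(C)C(=O)c1c(O)c([C@H](C2=C(O)C(C)(C)C(=O)C(C)(C)C2=O)C(C)C)c(O)c([C@H](C2=C(O)C(C)(C)C(=O)C(C)(C)C2=O)C(C)C)c1O | target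

**Step count.** Total: 13 steps. Longest linear sequence: 12 steps (1, 2, 3, 5, 6, 7, 8, 9, 10, 11, 12, 13); step 4 is the side branch that joins at step 9.

**Steps most likely to fail**

Step 9. The amine-mediated generation of the vinylketene may lead to ketene oligomerisation or amine-induced decomposition of the acid chloride faster than capture by the hindered siloxyalkyne, and the labile silyloxycyclobutenone may be lost on handling. The fallback generates the same vinylketene without base from a simpler cyclobutenone. Aldehyde 9 is oxidised under Pinnick conditions (NaClO2, NaH2PO4, 2-methylbut-2-ene) to (3S)-3-(SynBn)-4-methylpentanoic acid F1, which oxalyl chloride converts into the acid chloride F2. Benzyl alcohol and trichloroethylene (KH) give benzyl 1,2-dichlorovinyl ether F3, which n-BuLi converts into benzyloxyethyne F4. Treating F2 with Et3N in the presence of F4 gives, by ketene–alkoxyalkyne [2+2] cycloaddition, 3-(benzyloxy)-4-[(1R)-1-(SynBn)-2-methylpropyl]cyclobut-2-en-1-one F5. Heating F5 with siloxyalkyne 7 in toluene at 80 °C opens F5 to vinylketene 15, which adds to 7 to give 16; this rearranges in the same flask, and the route is rejoined at 19.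

Step 2. Facial discrimination on an allenylidene bearing only an isopropyl group may be poor, and copper may promote cycloisomerisation of the enol onto the alkyne, which would destroy the methine. The fallback builds the same centre by conjugate addition. Syncarpic acid 3 is condensed with isobutyraldehyde (Knoevenagel, L-proline cat.) to 2,2,4,4-tetramethyl-6-(2-methylpropylidene)cyclohexane-1,3,5-trione F6. Asymmetric conjugate alkynylation with (trimethylsilyl)acetylene under a monovalent rhodium catalyst, Rh(acac)(C2H4)2 with a chiral bisphosphine, gives the silylalkyne F7, which has the spatial arrangement of 4 but reads (S) because silicon raises the alkynyl priority. K2CO3 in MeOH removes the silyl group and returns 4.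

Step 12. Acyl transfer may go to a phenoxide oxygen instead of carbon, or the Grignard reagent may add to a carbonyl group if phenol deprotonation is incomplete. The fallback changes both the order and the mode of activation. Silyl ether 19 is acylated with 21 in (CF3)2CHOH at rt, a Friedel–Crafts acylation promoted by the hydrogen-bonding solvent without a metal Lewis acid, to give 1-{2-(benzyloxy)-4-hydroxy-3,5-bis[(1R)-1-(SynBn)-2-methylpropyl]-6-[(triisopropylsilyl)oxy]phenyl}-2-methylpropan-1-one F8. Bu4NF/AcOH then removes the silyl group and returns 23.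

**Further compounds**

F1 | step 9 | (3S)-3-(SynBn)-4-methylpentanoic acid | OC(=O)C[C@H](C1=C(OCc2ccccc2)C(C)(C)C(=O)C(C)(C)C1=O)C(C)C
F2 | step 9 | (3S)-3-(SynBn)-4-methylpentanoyl chloride | ClC(=O)C[C@H](C1=C(OCc2ccccc2)C(C)(C)C(=O)C(C)(C)C1=O)C(C)C
F3 | step 9 | benzyl 1,2-dichlorovinyl ether | ClC=C(Cl)OCc1ccccc1
F4 | step 9 | benzyloxyethyne | C#COCc1ccccc1
F5 | step 9 | 3-(benzyloxy)-4-[(1R)-1-(SynBn)-2-methylpropyl]cyclobut-2-en-1-one | O=C1C=C(OCc2ccccc2)C1[C@H](C3=C(OCc4ccccc4)C(C)(C)C(=O)C(C)(C)C3=O)C(C)C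
F6 | step 2 | 2,2,4,4-tetramethyl-6-(2-methylpropylidene)cyclohexane-1,3,5-trione | CC(C)C=C1C(=O)C(C)(C)C(=O)C(C)(C)C1=O
F7 | step 2 | 5-hydroxy-2,2,6,6-tetramethyl-4-[(3S)-4-methyl-1-(trimethylsilyl)pent-1-yn-3-yl]cyclohex-4-ene-1,3-dione | C[Si](C)(C)C#C[C@H](C1=C(O)C(C)(C)C(=O)C(C)(C)C1=O)C(C)C
F8 | step 12 | 1-{2-(benzyloxy)-4-hydroxy-3,5-bis[(1R)-1-(SynBn)-2-methylpropyl]-6-[(triisopropylsilyl)oxy]phenyl}-2-methylpropan-1-one | CC(C)C(=O)c1c(O[Si](C(C)C)(C(C)C)C(C)C)c([C@H](C2=C(OCc3ccccc3)C(C)(C)C(=O)C(C)(C)C2=O)C(C)C)c(O)c([C@H](C2=C(OCc3ccccc3)C(C)(C)C(=O)C(C)(C)C2=O)C(C)C)c1OCc1ccccc1
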